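The cyclohex-2-enone ring (C1–C6, the only ring) is closed last, at C1–C6. The 4-hydroxy enone C1(=O)–C2=C3(CH3)–C4(OH) is read as a ring-opened β-methylbutenolide. A copper–bis(oxazoline) vinylogous Mukaiyama–Michael addition of 4-methyl-2-silyloxyfuran to a geranylgeranyl-bearing N-enoylpyrazole sets C4 and C5 (anti, which becomes cis in the ring). The precursor is thus a butenolide carrying a CH(geranylgeranyl)CH2C(=O)-pyrazole arm on its γ-carbon. In the key step its C6 titanium enolate is acylated by the lactone carbonyl (Dieckmann-type ring switch): the carbocycle forms, the C1 ketone and the free C4–OH appear without protecting groups, and the activating acyl group leaves as CO2 in the same flask.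

Key step: step 7

Remark: ring atoms are numbered as in the enone, C1 (C=O), C2, C3 (CH3), C4 (OH), C5 (side chain), C6. The target is the cis-(4S,5S) isomer. "Geranylgeranyl" means the (2E,6E,10E)-3,7,11,15-tetramethylhexadeca-2,6,10,14-tetraen-1-yl group, taken from commercial all-E geranylgeraniol.

Step 1
Reactants: 1 (2E,6E,10E)-geranylgeraniol
Product: 2 (2E,6E,10E)-geranylgeranyl bromide
Conditions: PBr3, Et2O, −10 °C
Reagents that add atoms: phosphorus tribromide, BrP(Br)Br
Why: Bromination of the primary allylic alcohol with PBr3 at low temperature is an SN2 displacement without allylic transposition, so the all-E chain should be kept.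

Step 2
Reactants: 2 geranylgeranyl bromide
Product: 3 (4E,8E,12E)-5,9,13,17-tetramethyloctadeca-1,4,8,12,16-pentaene
Conditions: CH2=CHMgBr, Li2CuCl4 (cat.), THF, −78 to 0 °C
Reagents that add atoms: vinylmagnesium bromide, C=C[Mg]Br
Why: Copper-catalysed allyl–vinyl cross-coupling of the Grignard reagent should attack the unhindered α-carbon rather than the tertiary γ-carbon, giving the skipped diene with the (E)-trisubstituted olefin intact.

Step 3
Reactants: 4 3,5-dimethyl-1H-pyrazole; 5 acryloyl chloride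
Product: 6 1-(3,5-dimethyl-1H-pyrazol-1-yl)prop-2-en-1-one
Conditions: Et3N, CH2Cl2, 0 °C
Reagents that add atoms: none
Why: N-Acylation of the pyrazole NH by the acid chloride gives the chelating, easily cleaved active amide.

Step 4
Reactants: 3 the pentaene; 6 the N-acryloylpyrazole (excess)
Product: 7 1-[(2E,5E,9E,13E)-6,10,14,18-tetramethylnonadeca-2,5,9,13,17-pentaenoyl]-3,5-dimethyl-1H-pyrazole
Conditions: second-generation Hoveyda–Grubbs catalyst RuCl2(H2IMes)(=CH–C6H4-2-O-i-Pr) (5 mol%), 1,4-benzoquinone (10 mol%), CH2Cl2, 40 °C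
Reagents that add atoms: none
Why: Olefin cross-metathesis between the only monosubstituted olefin of 3 and the electron-poor acrylamide-type partner should be selective over the trisubstituted olefins and give the (E)-enoyl product under thermodynamic control, with benzoquinone suppressing isomerisation of the skipped diene by ruthenium hydrides.

Step 5
Reactants: 8 4-methylfuran-2(5H)-one
Product: 9 4-methyl-2-(trimethylsilyloxy)furan
Conditions: Me3SiOTf, Et3N, CH2Cl2, 0 °C
Reagents that add atoms: trimethylsilyl trifluoromethanesulfonate, C[Si](C)(C)OS(=O)(=O)C(F)(F)F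
Why: Soft enolisation and O-silylation of the butenolide (γ-deprotonation after O-activation) gives the aromatic 2-silyloxyfuran, a vinylogous silyl enol ether.

Step 6
Reactants: 7 the N-enoylpyrazole; 9 the silyloxyfuran
Product: 10 1-[(3S,5E,9E,13E)-6,10,14,18-tetramethyl-3-[(2S)-3-methyl-5-oxo-2,5-dihydrofuran-2-yl]nonadeca-5,9,13,17-tetraenoyl]-3,5-dimethyl-1H-pyrazole
Conditions: Cu(OTf)2 (10 mol%), (S,S)-2,2′-isopropylidenebis(4-tert-butyl-2-oxazoline) (11 mol%), (CF3)2CHOH, 4 Å molecular sieves, CH2Cl2, −20 °C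
Reagents that add atoms: none
Why: In this vinylogous Mukaiyama–Michael addition Cu(OTf)2 with the (S,S)-bis(oxazoline) should bind 7 as a square-planar N2,O-chelate in its s-cis form and leave the Si face of C-β (the future C5) open, and the furan should add through its C5 in the compact Diels–Alder-like (endo) arrangement, so that C5 (S) is set by the ligand and C4 (S) by the anti (like) topicity, while (CF3)2CHOH takes the silyl group and protonates the copper enolate.

Step 7
Reactants: 10 the butenolide acylpyrazole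
Product: 13 (4S,5S)-4-hydroxy-3-methyl-5-[(2E,6E,10E)-3,7,11,15-tetramethylhexadeca-2,6,10,14-tetraen-1-yl]cyclohex-2-en-1-one, via β-keto acylpyrazole 11 (not isolated), via β-keto acid 12 (not isolated)
Conditions: TiCl4 (2.0 equiv), i-Pr2NEt (1.1 equiv), CH2Cl2 (0.01 M), −78 to −20 °C; then 1 M aq. HCl, THF, 35 °C
Reagents that add atoms: none
Why: Chelation of TiCl4 by the N-acylpyrazole (carbonyl O and N2) should allow selective soft enolisation at C6 with one equivalent of amine; the titanium enolate then attacks the lactone carbonyl C1 held on the same face of C4 (6-exo-trig addition to the C=O, through a 7-oxabicyclo[2.2.1]hept-2-en-1-olate tetrahedral intermediate), which collapses by cleavage of the strained C1–O bridge to the titanium chelate of 11 with the C4 oxygen released as alkoxide. The closest known reaction types are the titanium-mediated Dieckmann (Ti-Claisen) condensation and the ring-closing stage of the Hauser–Kraus and related phthalide-anion annulations, where an enolate acylated by a lactone gives a 4-hydroxy ketone. No stereocentre is formed: C4 (S) and C5 (S) come from step 6 and no bond to them is broken, C5 carries no acidic hydrogen and C6 ends as CH2. The selectivity needed is enolisation at C6 rather than at the γ-carbon C4 of the butenolide (which would epimerise C4 through the 2-oxidofuran); it is secured by the bidentate N,O-chelate, the limiting amount of base and the low temperature, and complete enolisation at −78 °C before warming also suppresses intermolecular Claisen condensation. Aqueous acid then hydrolyses the activated amide (directly or after lactonisation by the neighbouring C4–OH), and β-keto acid 12 loses CO2 through the usual six-membered transition state to give 13.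

Compound list
1 | (2E,6E,10E)-3,7,11,15-tetramethylhexadeca-2,6,10,14-tetraen-1-ol (geranylgeraniol) | CC(C)=CCC/C(C)=C/CC/C(C)=C/CC/C(C)=C/CO | starting material
2 | (2E,6E,10E)-1-bromo-3,7,11,15-tetramethylhexadeca-2,6,10,14-tetraene (geranylgeranyl bromide) | CC(C)=CCC/C(C)=C/CC/C(C)=C/CC/C(C)=C/CBr | intermediate
3 | (4E,8E,12E)-5,9,13,17-tetramethyloctadeca-1,4,8,12,16-pentaene | CC(C)=CCC/C(C)=C/CC/C(C)=C/CC/C(C)=C/CC=C | intermediate
4 | 3,5-dimethyl-1H-pyrazole | Cc1cc(C)[nH]n1 | starting material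
5 | acryloyl chloride | C=CC(=O)Cl | starting material
6 | 1-(3,5-dimethyl-1H-pyrazol-1-yl)prop-2-en-1-one | C=CC(=O)n1nc(C)cc1C | intermediate
7 | 1-[(2E,5E,9E,13E)-6,10,14,18-tetramethylnonadeca-2,5,9,13,17-pentaenoyl]-3,5-dimethyl-1H-pyrazole | CC(C)=CCC/C(C)=C/CC/C(C)=C/CC/C(C)=C/C/C=C/C(=O)n1nc(C)cc1C | intermediate
8 | 4-methylfuran-2(5H)-one | CC1=CC(=O)OC1 | starting material
9 | 4-methyl-2-(trimethylsilyloxy)furan | Cc1coc(O[Si](C)(C)C)c1 | intermediate
10 | 1-[(3S,5E,9E,13E)-6,10,14,18-tetramethyl-3-[(2S)-3-methyl-5-oxo-2,5-dihydrofuran-2-yl]nonadeca-5,9,13,17-tetraenoyl]-3,5-dimethyl-1H-pyrazole | CC(C)=CCC/C(C)=C/CC/C(C)=C/CC/C(C)=C/C[C@@H](CC(=O)n1nc(C)cc1C)[C@@H]2OC(=O)C=C2C | intermediate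
11 | 1-{[(5S,6S)-5-hydroxy-4-methyl-2-oxo-6-[(2E,6E,10E)-3,7,11,15-tetramethylhexadeca-2,6,10,14-tetraen-1-yl]cyclohex-3-en-1-yl]carbonyl}-3,5-dimethyl-1H-pyrazole (titanium chelate/enol in the flask; the carbonyl-bearing ring carbon, target C6, is not configurationally defined) | CC(C)=CCC/C(C)=C/CC/C(C)=C/CC/C(C)=C/C[C@H]1C(C(=O)n2nc(C)cc2C)C(=O)C=C(C)[C@H]1O | intermediate (not isolated)
12 | (5S,6S)-5-hydroxy-4-methyl-2-oxo-6-[(2E,6E,10E)-3,7,11,15-tetramethylhexadeca-2,6,10,14-tetraen-1-yl]cyclohex-3-ene-1-carboxylic acid | CC(C)=CCC/C(C)=C/CC/C(C)=C/CC/C(C)=C/C[C@H]1C(C(=O)O)C(=O)C=C(C)[C@H]1O | intermediate (not isolated)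
13 | (4S,5S)-4-hydroxy-3-methyl-5-[(2E,6E,10E)-3,7,11,15-tetramethylhexadeca-2,6,10,14-tetraen-1-yl]cyclohex-2-en-1-one | CC(C)=CCC/C(C)=C/CC/C(C)=C/CC/C(C)=C/C[C@H]1CC(=O)C=C(C)[C@H]1O | target

Total step count: 7. Longest linear sequence: 5 steps (1 → 2 → 3 → 7 → 10 → 13; steps 1, 2, 4, 6 and 7).

Steps most likely to fail

Step 7. The configuration at C4 may be lost before closure: γ-deprotonation of the butenolide to the 2-oxidofuran and reprotonation, or a retro-Michael/Michael sequence, would lead to closure from the wrong C4 epimer. Fallback: the route sets out from 10 under the same protocol and, after chromatographic separation, takes the 4,5-trans isomer (4R,5S)-4-hydroxy-3-methyl-5-[(2E,6E,10E)-3,7,11,15-tetramethylhexadeca-2,6,10,14-tetraen-1-yl]cyclohex-2-en-1-one F1 on. Mitsunobu inversion at C4 (4-nitrobenzoic acid, PPh3, DIAD, THF, 0 °C) should give (1S,6S)-2-methyl-4-oxo-6-[(2E,6E,10E)-3,7,11,15-tetramethylhexadeca-2,6,10,14-tetraen-1-yl]cyclohex-2-en-1-yl 4-nitrobenzoate F2, and mild methanolysis (K2CO3, MeOH, 0 °C) comes back to the route at 13.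

Step 6. Facial or anti/syn selectivity in the C4–C5 bond formation may be poor with the acylpyrazole template and the 4-methyl-substituted furan. Fallback: it sets out from 3 and 9 and uses the oxazolidinone template, for which anti-selective copper–bis(oxazoline) additions of silyloxyfurans are established. Cross-metathesis of 3 with commercial 3-acryloyl-1,3-oxazolidin-2-one should give 3-[(2E,5E,9E,13E)-6,10,14,18-tetramethylnonadeca-2,5,9,13,17-pentaenoyl]-1,3-oxazolidin-2-one F3. Addition of 9 under Cu(OTf)2/(S,S)-bis(oxazoline) with (CF3)2CHOH should give 3-[(3S,5E,9E,13E)-6,10,14,18-tetramethyl-3-[(2S)-3-methyl-5-oxo-2,5-dihydrofuran-2-yl]nonadeca-5,9,13,17-tetraenoyl]-1,3-oxazolidin-2-one F4. Cleavage with LiOH/H2O2 (THF/H2O, 0 °C) should give (3S,5E,9E,13E)-6,10,14,18-tetramethyl-3-[(2S)-3-methyl-5-oxo-2,5-dihydrofuran-2-yl]nonadeca-5,9,13,17-tetraenoic acid F5, and coupling with 4 (EDC·HCl, DMAP, CH2Cl2) comes back to the route at 10.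

Step 4. Metathesis at the trisubstituted olefins and ruthenium hydride migration of the skipped diene may compete with the wanted cross-metathesis. Fallback: it sets out from 2 and avoids metathesis. Stille coupling of 2 with ethyl (E)-3-(tributylstannyl)acrylate (Pd2(dba)3, AsPh3, THF, 50 °C) should give ethyl (2E,5E,9E,13E)-6,10,14,18-tetramethylnonadeca-2,5,9,13,17-pentaenoate F6. Neutral ester cleavage (Me3SnOH, 1,2-dichloroethane, 60 °C) should give (2E,5E,9E,13E)-6,10,14,18-tetramethylnonadeca-2,5,9,13,17-pentaenoic acid F7, and coupling with 4 (EDC·HCl, DMAP, CH2Cl2) comes back to the route at 7.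

Further compounds
F1 | step 7 | (4R,5S)-4-hydroxy-3-methyl-5-[(2E,6E,10E)-3,7,11,15-tetramethylhexadeca-2,6,10,14-tetraen-1-yl]cyclohex-2-en-1-one | CC(C)=CCC/C(C)=C/CC/C(C)=C/CC/C(C)=C/C[C@H]1CC(=O)C=C(C)[C@@H]1O
F2 | step 7 | (1S,6S)-2-methyl-4-oxo-6-[(2E,6E,10E)-3,7,11,15-tetramethylhexadeca-2,6,10,14-tetraen-1-yl]cyclohex-2-en-1-yl 4-nitrobenzoate | CC(C)=CCC/C(C)=C/CC/C(C)=C/CC/C(C)=C/C[C@H]1CC(=O)C=C(C)[C@H]1OC(=O)c2ccc(cc2)[N+](=O)[O-]
F3 | step 6 | 3-[(2E,5E,9E,13E)-6,10,14,18-tetramethylnonadeca-2,5,9,13,17-pentaenoyl]-1,3-oxazolidin-2-one | CC(C)=CCC/C(C)=C/CC/C(C)=C/CC/C(C)=C/C/C=C/C(=O)N1CCOC1=O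
F4 | step 6 | 3-[(3S,5E,9E,13E)-6,10,14,18-tetramethyl-3-[(2S)-3-methyl-5-oxo-2,5-dihydrofuran-2-yl]nonadeca-5,9,13,17-tetraenoyl]-1,3-oxazolidin-2-one | CC(C)=CCC/C(C)=C/CC/C(C)=C/CC/C(C)=C/C[C@@H](CC(=O)N1CCOC1=O)[C@@H]2OC(=O)C=C2C
F5 | step 6 | (3S,5E,9E,13E)-6,10,14,18-tetramethyl-3-[(2S)-3-methyl-5-oxo-2,5-dihydrofuran-2-yl]nonadeca-5,9,13,17-tetraenoic acid | CC(C)=CCC/C(C)=C/CC/C(C)=C/CC/C(C)=C/C[C@@H](CC(=O)O)[C@@H]1OC(=O)C=C1C
F6 | step 4 | ethyl (2E,5E,9E,13E)-6,10,14,18-tetramethylnonadeca-2,5,9,13,17-pentaenoate | CC(C)=CCC/C(C)=C/CC/C(C)=C/CC/C(C)=C/C/C=C/C(=O)OCC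
F7 | step 4 | (2E,5E,9E,13E)-6,10,14,18-tetramethylnonadeca-2,5,9,13,17-pentaenoic acid | CC(C)=CCC/C(C)=C/CC/C(C)=C/CC/C(C)=C/C/C=C/C(=O)O
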